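## The problem

Compound 17 is a depside: the carboxyl carbon of ring A (2,4-dimethoxy-6-propylbenzoyl) is bound through an ester oxygen to C3 of ring B, a 2,4-dihydroxy-6-propylbenzoic acid, so the ester oxygen sits between two free hydroxyls and the ester carbonyl between a methoxyl and a propyl group. There is no stereocentre and no ring to close; the difficulty is regiochemistry and sensitivity. Ring B carries five different substituents in fixed order, and acylating a preformed 2,3,4-trioxygenated 6-propylbenzoate would mean telling three neighbouring hydroxyls apart and reaching the most crowded one. The ester bond joins a di-ortho-substituted acid to a di-ortho-substituted phenol. Three features forbid rough treatment: the ortho,para-dihydroxybenzoic acid loses CO2 on heating or in strong acid, the aryl ester can be cleaved or shifted to a neighbouring phenoxide by base, and the two methyl ethers of ring A exclude a late global demethylation, so the ring B hydroxyls need groups that come off separately. The opening is that ring B without its carboxyl carbon, as in diphenol 13, has a mirror plane through the ester-bearing carbon (C1 of the phenyl ester) and the propyl-bearing carbon (C4). Its two CH carbons, C3 and C5, are then identical, each ortho to one hydroxyl and para to the other. The carboxyl carbon can thus be attached last without a regiochemical choice, and both rings can come from the same phenol, divarinol 1.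

## Retrosynthesis

**17 to 16.** The carboxyl group of 17 is taken back to the formyl group of aldehyde 16; no skeletal bond is cut. A protected carboxyl would need a further deprotection on a molecule that tolerates neither base nor heat. An aldehyde is oxidized under buffered, cold chlorite conditions. The forward step must spare two free phenols and the one remaining ring B CH.

**16 to 13 and 14.** The bond between the ring B CH carbon and the formyl carbon is cut, giving diphenol 13 and formaldehyde 14. The neighbouring cut, the ester C–O bond at the acid or aldehyde stage, would leave a ring B piece whose middle hydroxyl must be acylated in preference to its two neighbours. Cutting the C–C bond first removes all asymmetry from ring B. The forward reaction must formylate once, ortho to a free hydroxyl, on ring B only, and leave the ester in place.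

**13 to 12.** The two flanking hydroxyls are masked as methoxymethyl ethers in ester 12. Acetals are chosen because acid removes them without touching the ring A methyl ethers. They are also the directing groups needed two stages back.

**12 to 10 and 6.** The acyl C–O bond of the ester is cut, giving acid 10 (activated as chloride 11) and phenol 6. Phenol 6 has only its middle hydroxyl free, so the acylation has no choice of site. The forward reaction must join two hindered partners. The electron-rich aroyl chloride and a preformed phenoxide are used for that.

**6 to 3, then 1 and 2.** The C–O bond of the middle oxygen is cut, leading through boronate 5 and aryllithium 4 to bis-acetal 3. Starting from a pyrogallol would bring back the differentiation problem. Here the middle oxygen is introduced last, at the carbon between the two acetal oxygens that lithiates most readily. Bis-acetal 3 comes from divarinol 1 and two equivalents of chloromethyl methyl ether 2.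

**10 to 9, 7 and 1.** The carboxyl carbon of ring A is removed through aldehyde 9 (formed via iminium salt 8) to dimethyl ether 7. Electrophilic formylation is chosen over lithiation because lithiation of 7 would go between the two methoxyls and give the wrong acid. Ether 7 is the dimethyl ether of 1, so one phenol feeds both rings.

## Roads not taken

**Alternative 1:** Ring A would be cut at its C1–C6 bond, so that the depside ester is made on an open polyketide chain and the arene is folded afterwards. In the forward sense, benzyl 2,4-bis(benzyloxy)-3-(3,5,7-trioxodecanoyloxy)-6-propylbenzoate A2 would undergo base-mediated aldol condensation between C2 and C7 of its chain. Dehydration and enolization would give benzyl 2,4-bis(benzyloxy)-3-(2,4-dihydroxy-6-propylbenzoyloxy)-6-propylbenzoate A1.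
- Merits: the ester bond is formed with an unhindered open-chain acyl donor, so the coupling of two crowded arenes is avoided. Here it is better than the chosen plan. The substitution pattern of ring A follows from the chain.
- Weak points: A2 is an aryl ester of a 3,5-diketo acid. The enol oxygen at C5 can close onto the ester carbonyl and expel the ring B phenoxide as a 4-hydroxy-2-pyrone forms. The Claisen mode of folding also releases the phenol. Both paths destroy the bond the route is meant to keep. After A1, two O-methylations (one on a hydrogen-bonded salicylate hydroxyl) and removal of three benzyl groups remain. The ring B partner with a free middle hydroxyl still has to be made, which is the differentiation problem again.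
- Comparison: the chosen plan is shorter and uses only stable arenes. It accepts the hindered acylation, which the electron-rich aroyl chloride and a naked phenoxide are expected to manage.

**Alternative 2:** The aryl–oxygen bond at C3 of ring B would be cut with reversed polarity. Benzyl 2,4-bis(benzyloxy)-3-iodo-6-propylbenzoate A4 would undergo iodine–magnesium exchange with iPrMgCl·LiCl. The resulting aryl carbon would attack a peroxide oxygen of bis(2,4-dimethoxy-6-propylbenzoyl) peroxide A5, giving benzyl 2,4-bis(benzyloxy)-3-(2,4-dimethoxy-6-propylbenzoyloxy)-6-propylbenzoate A3. Hydrogenolysis would finish the synthesis.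
- Merits: the carboxyl carbon is present from the start, no oxidation is run on a free electron-rich phenol, and the last step is neutral hydrogenolysis. For a product that decarboxylates and can suffer acyl shift, this ending is gentler than the chosen one.
- Weak points: A4 needs iodine at C3, between two oxygens, and not at the open C5. That is the regiochemical problem the chosen plan removes by symmetry. A5 is an electron-rich diaroyl peroxide, prone to ionic decomposition and a handling hazard, and only one of its two ring A units reaches the product. The arylmagnesium is flanked by two benzyloxy groups, lives beside a benzyl ester, and may react with the peroxide by electron transfer.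
- Comparison: step counts are similar. The chosen plan offers ordinary reagents, both halves from 1 and no positional question on ring B. It pays with a C–H functionalization on an unprotected diphenol ester and a final oxidation.

**Alternative 3:** Ring B would be cut at C1–C6 and C2–C3 and built by annulation. Dibenzyl malonate A8 would add to the β-carbon of (E)-2-oxohept-3-en-1-yl 2,4-dimethoxy-6-propylbenzoate A7. The enolate of the acyloxymethyl ketone would then close onto one malonate ester. This gives racemic benzyl trans-3-(2,4-dimethoxy-6-propylbenzoyloxy)-2-hydroxy-4-oxo-6-propylcyclohex-2-ene-1-carboxylate A6. Dehydrogenation to the arene and hydrogenolysis of the benzyl ester would follow.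
- Merits: the ester bond of A7 is made on a primary carbon, for example by carboxylate alkylation, which is indifferent to the crowding of the ring A acid. This is better than step 6 of the chosen plan. The carboxyl carbon and the oxygen pattern of ring B arrive in one operation. The two stereocentres of A6 are erased on aromatization and need no control.
- Weak points: the Claisen closure must use the enolate carbon that bears the aroyloxy group. Under alkoxide base that enolate can pass its aroyl group to a neighbouring oxygen or lose it. The aromatization of A6 needs a halogen or quinone oxidant that must spare the electron-rich ring A, the enol ester and the benzyl ester. Such dehydrogenations are often the poorest step of a sequence.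
- Comparison: length is comparable. The chosen plan keeps both rings aromatic throughout and changes oxidation level only once, at the formyl group.

Key step: step 8

Assumption: divarinol 1 is bought as such, and the target, which has no stereocentre, is made as a single achiral compound.

## Route

Step 1
Reactants: 1 divarinol (5-propylbenzene-1,3-diol); 2 chloromethyl methyl ether (two equivalents in all, one per hydroxyl)
Product: 3 1,3-bis(methoxymethoxy)-5-propylbenzene
Conditions: iPr2NEt, CH2Cl2, 0 °C → rt
Reagents that add atoms: chloromethyl methyl ether (second equivalent), COCCl
Why: Williamson-type O-alkylation of each of the two phenols by one molecule of the α-chloro ether; the acetals are the directing groups for step 2 and are later removed by acid that leaves aryl methyl ethers alone.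

Step 2
Reactants: 3 1,3-bis(methoxymethoxy)-5-propylbenzene
Product: 6 2,6-bis(methoxymethoxy)-4-propylphenol, via aryllithium 4 (not isolated), via dimethyl arylboronate 5 (not isolated)
Conditions: n-BuLi, THF, 0 °C; B(OMe)3, −78 °C → rt; 30% aq H2O2, 0 °C → rt
Reagents that add atoms: hydrogen peroxide, OO
Why: Directed ortho-metalation at the carbon between the two acetal oxygens (both chelate lithium), borylation, and oxidative 1,2-shift of the aryl group from boron to oxygen; the lithium methoxide set free keeps the peroxide step basic.

Step 3
Reactants: 1 divarinol (5-propylbenzene-1,3-diol)
Product: 7 1,3-dimethoxy-5-propylbenzene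
Conditions: MeI (2.5 equiv), K2CO3, acetone, reflux
Reagents that add atoms: iodomethane, CI
Why: Williamson ether synthesis on both phenols; C-methylation is not expected with a carbonate base in acetone.

Step 4
Reactants: 7 1,3-dimethoxy-5-propylbenzene
Product: 9 2,4-dimethoxy-6-propylbenzaldehyde, via aryl iminium chloride 8 (not isolated)
Conditions: POCl3, DMF, 0 → 70 °C; then ice-water, rt
Reagents that add atoms: N,N-dimethylformamide, CN(C)C=O; water, O
Why: Vilsmeier–Haack formylation; the chloroiminium ion should attack the carbon para to one methoxyl and ortho to the other in preference to the carbon squeezed between the two methoxyls, and the iminium salt 8 is hydrolysed on quenching.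

Step 5
Reactants: 9 2,4-dimethoxy-6-propylbenzaldehyde
Product: 10 2,4-dimethoxy-6-propylbenzoic acid
Conditions: NaClO2, NaH2PO4, 2-methyl-2-butene, t-BuOH/H2O, rt
Reagents that add atoms: sodium chlorite, [Na+].[O-]Cl=O
Why: Pinnick oxidation; chlorous acid converts the aldehyde to the acid and the alkene removes the HOCl that would otherwise chlorinate the electron-rich ring.

Step 6
Reactants: 10 2,4-dimethoxy-6-propylbenzoic acid; 6 2,6-bis(methoxymethoxy)-4-propylphenol
Product: 12 2,6-bis(methoxymethoxy)-4-propylphenyl 2,4-dimethoxy-6-propylbenzoate, via acid chloride 11 (not isolated)
Conditions: (COCl)2, cat. DMF, CH2Cl2, 0 °C → rt, evaporate; then sodium salt of 6 (NaH, THF), 0 °C → rt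
Reagents that add atoms: none
Why: Acylation of a sodium phenoxide by an aroyl chloride; both partners are di-ortho-substituted, but the electron-rich chloride 11 ionizes easily toward a linear acylium ion and the naked phenoxide is a strong oxygen nucleophile, while the acetals are inert to base.

Step 7
Reactants: 12 2,6-bis(methoxymethoxy)-4-propylphenyl 2,4-dimethoxy-6-propylbenzoate
Product: 13 2,6-dihydroxy-4-propylphenyl 2,4-dimethoxy-6-propylbenzoate
Conditions: 1.25 M HCl in MeOH, THF, 0 °C → rt
Reagents that add atoms: none
Why: Acid-catalysed acetal exchange; methanol takes up the methoxymethyl cations as dimethoxymethane so that no formaldehyde equivalent is left to alkylate the freed resorcinol ring, and dilute acid at room temperature spares the shielded aryl ester, the methyl ethers and, having no phenoxide, gives no acyl shift.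

Step 8
Reactants: 13 2,6-dihydroxy-4-propylphenyl 2,4-dimethoxy-6-propylbenzoate; 14 formaldehyde (used as paraformaldehyde)
Product: 16 3-formyl-2,6-dihydroxy-4-propylphenyl 2,4-dimethoxy-6-propylbenzoate, via hydroxymethyl diphenol 15 (not isolated)
Conditions: anhydrous MgCl2, Et3N, (CH2O)n, THF, 65 °C; then cold 1 M HCl
Reagents that add atoms: none
Why: Casnati–Skattebøl ortho-formylation: MgCl2 and Et3N turn a ring B hydroxyl of 13 into a chloromagnesium phenoxide, the divalent magnesium binds monomeric formaldehyde, and the carbon ortho to that oxygen attacks it through a six-membered chelate transition state to give, after tautomerization, the magnesium salt of salicyl alcohol 15. A second formaldehyde then accepts hydride from the magnesium-bound benzylic alkoxide (Oppenauer-type transfer), leaving the chelated salicylaldehyde 16 and methanol. No ring is closed and no stereocentre is formed. The step needs selectivity between the rings, between one and two formylations, and between ring carbon and ester carbonyl. Ring A has no hydroxyl to anchor magnesium, so formaldehyde is delivered only to ring B, whose two CH carbons are mirror images, each ortho to one hydroxyl and para to the other, so either gives the same product. After the first formylation the remaining CH is governed by the hydroxyl para to the new formyl group, whose phenoxide is a vinylogous carboxylate and a poor nucleophile; with paraformaldehyde held near the two equivalents consumed, the reaction should stop at the mono-aldehyde. The ester carbonyl is shielded by the ortho methoxyl and propyl groups of ring A, so attack by the neighbouring phenoxide or by the amine should be slow. Cold dilute HCl releases 16 from its magnesium chelate.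

Step 9
Reactants: 16 3-formyl-2,6-dihydroxy-4-propylphenyl 2,4-dimethoxy-6-propylbenzoate
Product: 17 3-(2,4-dimethoxy-6-propylbenzoyloxy)-2,4-dihydroxy-6-propylbenzoic acid (CNP0211929.0)
Conditions: NaClO2, NaH2PO4, 2-methyl-2-butene (large excess), t-BuOH/THF/H2O, 0 °C → rt
Reagents that add atoms: sodium chlorite, [Na+].[O-]Cl=O
Why: Pinnick oxidation of a salicylaldehyde; the alkene traps HOCl before it can chlorinate the free CH of ring B, the cold buffered medium spares the ester, and the acid is isolated without heating to avoid decarboxylation.

## Compound list

1 | divarinol (5-propylbenzene-1,3-diol) | CCCc1cc(O)cc(O)c1 | starting material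
2 | chloromethyl methyl ether | COCCl | starting material
3 | 1,3-bis(methoxymethoxy)-5-propylbenzene | CCCc1cc(OCOC)cc(OCOC)c1 | intermediate
4 | [2,6-bis(methoxymethoxy)-4-propylphenyl]lithium | CCCc1cc(OCOC)c([Li])c(OCOC)c1 | intermediate
5 | dimethyl [2,6-bis(methoxymethoxy)-4-propylphenyl]boronate | CCCc1cc(OCOC)c(B(OC)OC)c(OCOC)c1 | intermediate
6 | 2,6-bis(methoxymethoxy)-4-propylphenol | CCCc1cc(OCOC)c(O)c(OCOC)c1 | intermediate
7 | 1,3-dimethoxy-5-propylbenzene | CCCc1cc(OC)cc(OC)c1 | intermediate
8 | (2,4-dimethoxy-6-propylbenzylidene)dimethylammonium chloride | CCCc1cc(OC)cc(OC)c1C=[N+](C)C.[Cl-] | intermediate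
9 | 2,4-dimethoxy-6-propylbenzaldehyde | CCCc1cc(OC)cc(OC)c1C=O | intermediate
10 | 2,4-dimethoxy-6-propylbenzoic acid | CCCc1cc(OC)cc(OC)c1C(=O)O | intermediate
11 | 2,4-dimethoxy-6-propylbenzoyl chloride | CCCc1cc(OC)cc(OC)c1C(=O)Cl | intermediate
12 | 2,6-bis(methoxymethoxy)-4-propylphenyl 2,4-dimethoxy-6-propylbenzoate | CCCc1cc(OC)cc(OC)c1C(=O)Oc1c(OCOC)cc(CCC)cc1OCOC | intermediate
13 | 2,6-dihydroxy-4-propylphenyl 2,4-dimethoxy-6-propylbenzoate | CCCc1cc(OC)cc(OC)c1C(=O)Oc1c(O)cc(CCC)cc1O | intermediate
14 | formaldehyde (used as paraformaldehyde) | C=O | starting material
15 | 2,6-dihydroxy-3-(hydroxymethyl)-4-propylphenyl 2,4-dimethoxy-6-propylbenzoate (present as its magnesium salt) | CCCc1cc(OC)cc(OC)c1C(=O)Oc1c(O)cc(CCC)c(CO)c1O | intermediate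
16 | 3-formyl-2,6-dihydroxy-4-propylphenyl 2,4-dimethoxy-6-propylbenzoate | CCCc1cc(OC)cc(OC)c1C(=O)Oc1c(O)cc(CCC)c(C=O)c1O | intermediate
17 | 3-(2,4-dimethoxy-6-propylbenzoyloxy)-2,4-dihydroxy-6-propylbenzoic acid (CNP0211929.0) | CCCc1cc(OC)cc(OC)c1C(=O)Oc1c(O)cc(CCC)c(C(=O)O)c1O | target

## Step count and risks

Total steps: 9. Longest linear sequence: 7 steps (steps 3, 4, 5, 6, 7, 8 and 9, from 1 to 17). The ring B branch (steps 1 and 2) joins at step 6.

**Step 8 (key step).** Ring B of 13 is a resorcinol and far more nucleophilic than the simple phenols on which this formylation is usually run. The most likely failure is condensation at the benzylic alkoxide stage with a second molecule of diphenol, giving methylene-bridged material. The second is a shift of the aroyl group to a flanking phenoxide under the basic magnesium conditions. The fallback sets out from 13 and comes back at 16. It is a Rieche formylation with Cl2CHOMe and TiCl4 in CH2Cl2 at −20 to 0 °C, an electrophilic substitution under Lewis-acidic conditions with no phenoxide and no free formaldehyde. The titanium phenoxide directs the reagent ortho to oxygen and gives racemic 3-[chloro(methoxy)methyl]-2,6-dihydroxy-4-propylphenyl 2,4-dimethoxy-6-propylbenzoate F1, which aqueous work-up hydrolyses to 16. Ring A is deactivated by its carbonyl group and not bound to titanium, so it should react more slowly than ring B.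

**Step 9.** The likely failures are chlorination of the remaining ring B CH by HOCl that escapes the scavenger, and loss of CO2 from the product during isolation. The fallback sets out from 13 and comes back at 17, bypassing 16. It is a direct ortho-carboxylation of the diphenol with methyl magnesium carbonate, MeOMgOCO2Me, in DMF at about 120 °C, followed by cold dilute HCl. The magnesium chelate of the hydroxy acid is stable to the heat and no electrophilic chlorine is involved. It asks the ester to survive hot basic DMF, which the behaviour of 13 in step 8 would already have tested in milder form.

**Step 6.** The acylation may stall between the two di-ortho-substituted partners, and the chloride would then be lost to hydrolysis on work-up. The fallback sets out from 10 and 6 and comes back at 12. Acid 10 is converted with cyanuric fluoride and pyridine in CH2Cl2 into 2,4-dimethoxy-6-propylbenzoyl fluoride F2. This is a smaller and more robust acyl donor that can be purified. It is heated with the potassium phenoxide of 6, made with KN(SiMe3)2 in THF.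

**Step 4.** Attack at the carbon between the two methoxyls could compete with the wanted position and give an inseparable aldehyde isomer. The fallback sets out from 7 and comes back at 10, bypassing 9 and step 5. Bromination with NBS in MeCN at 0 °C, which is strongly para-directed by methoxyl, gives 2-bromo-1,5-dimethoxy-3-propylbenzene F3. Bromine–lithium exchange with n-BuLi in THF at −78 °C gives (2,4-dimethoxy-6-propylphenyl)lithium F4, which is quenched with CO2 and acidified to 10.

## Further compounds

F1 | step 8 | racemic 3-[chloro(methoxy)methyl]-2,6-dihydroxy-4-propylphenyl 2,4-dimethoxy-6-propylbenzoate | CCCc1cc(OC)cc(OC)c1C(=O)Oc1c(O)cc(CCC)c(C(Cl)OC)c1O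
F0 | step 9 | none | none
F2 | step 6 | 2,4-dimethoxy-6-propylbenzoyl fluoride | CCCc1cc(OC)cc(OC)c1C(F)=O
F3 | step 4 | 2-bromo-1,5-dimethoxy-3-propylbenzene | CCCc1cc(OC)cc(OC)c1Br
F4 | step 4 | (2,4-dimethoxy-6-propylphenyl)lithium | CCCc1cc(OC)cc(OC)c1[Li]
A1 | alternative 1 | benzyl 2,4-bis(benzyloxy)-3-(2,4-dihydroxy-6-propylbenzoyloxy)-6-propylbenzoate | CCCc1cc(O)cc(O)c1C(=O)Oc1c(OCc2ccccc2)cc(CCC)c(C(=O)OCc2ccccc2)c1OCc1ccccc1
A2 | alternative 1 | benzyl 2,4-bis(benzyloxy)-3-(3,5,7-trioxodecanoyloxy)-6-propylbenzoate | CCCC(=O)CC(=O)CC(=O)CC(=O)Oc1c(OCc2ccccc2)cc(CCC)c(C(=O)OCc2ccccc2)c1OCc1ccccc1
A3 | alternative 2 | benzyl 2,4-bis(benzyloxy)-3-(2,4-dimethoxy-6-propylbenzoyloxy)-6-propylbenzoate | CCCc1cc(OC)cc(OC)c1C(=O)Oc1c(OCc2ccccc2)cc(CCC)c(C(=O)OCc2ccccc2)c1OCc1ccccc1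
A4 | alternative 2 | benzyl 2,4-bis(benzyloxy)-3-iodo-6-propylbenzoate | CCCc1cc(OCc2ccccc2)c(I)c(OCc2ccccc2)c1C(=O)OCc1ccccc1
A5 | alternative 2 | bis(2,4-dimethoxy-6-propylbenzoyl) peroxide | CCCc1cc(OC)cc(OC)c1C(=O)OOC(=O)c1c(CCC)cc(OC)cc1OC
A6 | alternative 3 | racemic benzyl trans-3-(2,4-dimethoxy-6-propylbenzoyloxy)-2-hydroxy-4-oxo-6-propylcyclohex-2-ene-1-carboxylate | CCC[C@@H]1CC(=O)C(OC(=O)c2c(CCC)cc(OC)cc2OC)=C(O)[C@H]1C(=O)OCc1ccccc1
A7 | alternative 3 | (E)-2-oxohept-3-en-1-yl 2,4-dimethoxy-6-propylbenzoate | CCC/C=C/C(=O)COC(=O)c1c(CCC)cc(OC)cc1OC
A8 | alternative 3 | dibenzyl malonate | O=C(CC(=O)OCc1ccccc1)OCc1ccccc1
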